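20.4 is the first number on the board for oak: free monomer charged divided by initiator charged, the ration, which textbooks call the target degree of polymerisation. Maple's ration is 7.14. The average chain is the ration times the fraction of free monomer reacted, divided by the fraction of initiator that began a chain.

all flasks: initiator 28 mM

| run | free monomer | remark | time |
|---|---|---|---|
| midnight | 0.34 M | run made earlier |  |
| oak | 0.57 M |  | 2.5 d |
| maple | 0.20 M |  | 2.5 d |

midnight run (percent of the free monomer charged)

| time / h | monomer in chains / % | free monomer / % |
|---|---|---|
| 5.00 | 5 | 94 |
| 15.0 | 20 | 81 |
| 25.0 | 37 | 64 |
| 40.0 | 54 | 43 |

(each reading ± 1.5 percentage points)

- which of the two ends with the longer chains by the average number of monomer units in a chain (chains begun, living or dead) ("neither" if they lie within 10%) (oak / maple / neither)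
- average number of monomer units in a chain (chains begun, living or dead) at the end, oak
- average number of monomer units in a chain (chains begun, living or dead) at the end, maple

- the average divides the monomer in chains by the number of chains begun, living and dead together
- the numbers in the tables scatter with a standard deviation of 1.5 percentage points
- steps thought possible: free monomer + initiator -> living end + monomer in chains; free monomer + living end -> monomer in chains + living end; initiator -> spent initiator
- the earlier runs do not show the number of chains; that part of a forecast is a guess

Two chemists read the midnight run, whose ration is 12.1. The first says one initiator makes one chain, so the ration is a ceiling on the average. Oak's ration is larger than maple's by a factor 2.86, far outside the margin of 10%, so oak has the longer chains.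

The second says the start step and the growth step both carry free monomer as a factor, so their ratio holds none of it. With the same 28 mM of initiator, oak and maple should then share one length, near the 6.56 units per initiator that the midnight run shows at 40.0 h, and the answer is neither.

My reckoning sides with the first. That length in oak means 32.2% of its charge reacted at 2.5 d, less than the 54% the midnight run reached in a shorter time with a smaller charge. The number of chains stays a guess.

The forecast names the same flask as the first chemist: oak, with 18 for oak (range 14 to 32) and 7 for maple (range 5 to 15). Of those ranges it says: “Decay would mean fewer chains and longer averages, so my ranges stretch upward”.

The simulation gives oak, with 19.4 for oak and 7.87 for maple.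

    free monomer + initiator → living end + monomer in chains (k = 0.00390 M⁻¹ min⁻¹)
    free monomer + living end → monomer in chains + living end, rate k2*[living end]*[free monomer] (k = 0.0200 M⁻¹ min⁻¹)
    initiator → spent initiator (k = 4.20 × 10⁻⁴ min⁻¹)

Oak's ration times 78.1% reacted, over 82.0% of its initiator standing as living ends, gives 19.4. Maple's ration times 64.5%, over 58.6%, gives 7.87, and maple's simulated average stands above its ration. The neighbour flask, maple with 0.12 M of free monomer, has ration 4.29; with 55.4% reacted over 45.0% this gives 5.27, and that flask stands at 5.27.

The runs are calculated on assumed constants, and the scatter is random.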